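The route rests on disconnecting both phenolic C–O bonds, C1–OH of the 3,5-dibromo ring A and C1′–OH of the 3′,4′,5′-tribromo ring B, back to formyl groups. Each of these carbons lies next to the ether-bearing carbon (C2, C2′), so an ortho-formyl group can first activate diaryl ether formation and then be exchanged for oxygen. One twofold Baeyer–Villiger (Dakin-type) oxidation turns the pentabromo dialdehyde into the bis-formate of the target, making both C–O bonds at once. The precursor is the diaryl ether carrying CHO at C1 and C1′ with all five bromines already in place, assembled by bromination of a salicylaldehyde and fluoride displacement.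

Key step: step 3

Assumption (chemistry): the target has no stereocentre, and rotation about the diaryl ether C–O bonds is fast at room temperature. It is therefore a single achiral compound and no step needs stereocontrol.

Numbering used below: on each ring the carbon that ends as C–OH (and starts as C–CHO) is C1 (ring A) or C1′ (ring B), and the ether-bearing carbon is C2 or C2′.

Step 1
Reactants: 1 4-bromo-2-hydroxybenzaldehyde
Product: 2 3,4,5-tribromo-2-hydroxybenzaldehyde
Conditions: Br2 (2.3 equiv), NaOAc (2.5 equiv), AcOH, rt → 50 °C; aq. NaHSO3 quench
Reagents that add atoms: bromine, BrBr
Why: Electrophilic aromatic bromination in which the hydroxyl (ortho/para), the formyl group (meta) and the C4 bromine (ortho) all point to C3 and C5, while the only other free carbon, C6, is meta to the hydroxyl and ortho to the formyl group, so the reaction should stop at the tribromide, and the anhydrous acetate-buffered medium disfavours ipso loss of the formyl group.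

Step 2
Reactants: 2 3,4,5-tribromo-2-hydroxybenzaldehyde; 3 3,5-dibromo-2-fluorobenzaldehyde (1.15 equiv)
Product: 4 3,4,5-tribromo-2-(2,4-dibromo-6-formylphenoxy)benzaldehyde
Conditions: Cs2CO3 (1.5 equiv), dry DMSO, 4 Å MS, 80 °C, N2
Reagents that add atoms: none
Why: Nucleophilic aromatic substitution (addition–elimination) in which the caesium phenoxide of 2 attacks the fluorine-bearing carbon of 3, the Meisenheimer charge being absorbed by the ortho formyl group and the ortho/para bromines; fluoride is by far the best leaving group present, the bromines of 3 are meta to its formyl group, and keeping the phenoxide as the limiting partner guards against a second displacement at the bromine para to the formyl group of ring B.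

Step 3
Reactants: 4 3,4,5-tribromo-2-(2,4-dibromo-6-formylphenoxy)benzaldehyde
Product: 5 3,4,5-tribromo-2-[2,4-dibromo-6-(formyloxy)phenoxy]phenyl formate
Conditions: mCPBA (4.5 equiv), CH2Cl2, 40 °C; aq. Na2S2O3, then brief cold aq. NaHCO3 wash; crude used directly
Reagents that add atoms: meta-chloroperoxybenzoic acid (mCPBA), OOC(=O)c1cccc(Cl)c1
Why: The peracid adds to each formyl carbonyl to give a peroxyhemiacetal (Criegee adduct), and the aryl group antiperiplanar to the O–O bond shifts from carbon to the inner peroxide oxygen as 3-chlorobenzoate departs, leaving an aryl formate; the sequence runs once on ring A and once on ring B. The closest known reaction type is the Baeyer–Villiger (Dakin-type) oxidation of ortho-alkoxy- and ortho-aryloxybenzaldehydes, halogenated examples included, to aryl formates. No ring is closed and no stereocentre is created. The selectivity required is aryl over hydride migration in both adducts, since hydride migration would end in carboxylic acids. It should be secured by the ether oxygen on C2 and C2′, ortho to each migrating carbon, whose lone pair stabilises the positive charge building up on the migrating ipso carbon, and by the non-basic, weakly acidic peracid medium in dichloromethane. The bromines (both meta to the migrating carbon on ring A; meta, para and meta on ring B) should slow the shift, hence the excess of peracid and gentle heating, while the aryl bromides and the diaryl ether are inert to the oxidant.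

Step 4
Reactants: 5 3,4,5-tribromo-2-[2,4-dibromo-6-(formyloxy)phenoxy]phenyl formate (crude)
Product: 6 3,4,5-tribromo-2-(2,4-dibromo-6-hydroxyphenoxy)phenol
Conditions: HCl (cat.), MeOH–THF, rt
Reagents that add atoms: none
Why: Acid-catalysed transesterification of both aryl formates with methanol, which should be fast because formates are the most labile esters and bromophenols are good leaving groups, while the acidic medium keeps both phenols protonated and so avoids phenoxide-driven Smiles-type scrambling of the ether and air oxidation; any formate lost during the work-up of step 3 is harmless because this step removes both.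

Compound list
1 | 4-bromo-2-hydroxybenzaldehyde | O=Cc1ccc(Br)cc1O | starting material
2 | 3,4,5-tribromo-2-hydroxybenzaldehyde | O=Cc1cc(Br)c(Br)c(Br)c1O | intermediate
3 | 3,5-dibromo-2-fluorobenzaldehyde | O=Cc1cc(Br)cc(Br)c1F | starting material
4 | 3,4,5-tribromo-2-(2,4-dibromo-6-formylphenoxy)benzaldehyde | O=Cc1cc(Br)cc(Br)c1Oc1c(C=O)cc(Br)c(Br)c1Br | intermediate
5 | 3,4,5-tribromo-2-[2,4-dibromo-6-(formyloxy)phenoxy]phenyl formate | O=COc1cc(Br)cc(Br)c1Oc1c(OC=O)cc(Br)c(Br)c1Br | intermediate
6 | 3,4,5-tribromo-2-(2,4-dibromo-6-hydroxyphenoxy)phenol | Oc1cc(Br)cc(Br)c1Oc1c(O)cc(Br)c(Br)c1Br | target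

Total step count: 4. Longest linear sequence: 4 steps (1 → 2 → 4 → 5 → 6); 3 is purchased and enters at step 2.

Steps most likely to fail

Step 3. Hydride rather than aryl migration may compete in one or both Criegee adducts, leading to over-oxidation to carboxylic acid. The oxidation may also stall after the first formyl group because the more heavily brominated ring migrates slowly. A change of oxidant (H2O2 with an areneseleninic acid catalyst) would be tried first, but the fallback proper removes the hydride altogether. It sets out from 4 and returns at 6. Addition of MeMgBr (THF, −78 °C, where bromine–magnesium exchange should not compete) to both formyl groups should give 1-[3,4,5-tribromo-2-[2,4-dibromo-6-(1-hydroxyethyl)phenoxy]phenyl]ethanol F1 as a diastereomer mixture. Dess–Martin oxidation should erase both carbinol centres to give 1-[2-(2-acetyl-4,6-dibromophenoxy)-3,4,5-tribromophenyl]ethanone F2. Baeyer–Villiger oxidation with trifluoroperacetic acid (TFAA, urea–H2O2, Na2HPO4, CH2Cl2), in which methyl is the only competitor and aryl migration is the rule for aryl methyl ketones, should give 2-(2-acetoxy-4,6-dibromophenoxy)-3,4,5-tribromophenyl acetate F3. Methanolysis (HCl, MeOH) should then deliver 6.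

Step 2. The doubly ortho-substituted, weakly nucleophilic phenoxide may substitute slowly. Fluoride may be displaced by adventitious hydroxide instead. Product may also be consumed by a second substitution at the bromine para to its formyl group. The fallback sets out from 1 and 3 and returns at 4. The less hindered and more nucleophilic phenoxide of 1 is coupled with 3 (Cs2CO3, DMSO, 60–80 °C) to give 3,5-dibromo-2-(5-bromo-2-formylphenoxy)benzaldehyde F4. The two missing bromines are then introduced on ring B with dibromoisocyanuric acid in concentrated H2SO4, a reagent that brominates deactivated arenes. The ether oxygen (ortho/para), the formyl group (meta) and the resident bromine (ortho) all direct to C3 and C5 of that ring, whereas ring A has no free position ortho or para to the ether oxygen, so 4 should result.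

Step 1. The second bromination may stall at the crowded C3 between hydroxyl and bromine, or ipso attack at C1 may cause loss of the formyl group. The fallback introduces the formyl group last. It does not set out from a numbered compound but replaces 1 by purchased 2,3-dibromophenol (Oc1cccc(Br)c1Br), and it returns at 2. Para-selective monobromination with Bu4NBr3 (CH2Cl2–MeOH, rt) should give 2,3,4-tribromophenol F5. Magnesium-mediated ortho-formylation (MgCl2, Et3N, paraformaldehyde, MeCN, reflux) at its only free ortho carbon should then give 2.

Further compounds
F1 | step 3 | 1-[3,4,5-tribromo-2-[2,4-dibromo-6-(1-hydroxyethyl)phenoxy]phenyl]ethanol (diastereomer mixture, racemic) | CC(O)c1cc(Br)cc(Br)c1Oc1c(C(C)O)cc(Br)c(Br)c1Br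
F2 | step 3 | 1-[2-(2-acetyl-4,6-dibromophenoxy)-3,4,5-tribromophenyl]ethanone | CC(=O)c1cc(Br)cc(Br)c1Oc1c(C(C)=O)cc(Br)c(Br)c1Br
F3 | step 3 | 2-(2-acetoxy-4,6-dibromophenoxy)-3,4,5-tribromophenyl acetate | CC(=O)Oc1cc(Br)cc(Br)c1Oc1c(OC(C)=O)cc(Br)c(Br)c1Br
F4 | step 2 | 3,5-dibromo-2-(5-bromo-2-formylphenoxy)benzaldehyde | O=Cc1cc(Br)cc(Br)c1Oc1cc(Br)ccc1C=O
F5 | step 1 | 2,3,4-tribromophenol | Oc1ccc(Br)c(Br)c1Br
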